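**The invariant.** Every coupling in these flasks takes one substrate of either hand and one coupling partner and makes one product of that hand, so the coupling partner stays ahead of the two substrates together by a constant 0.100 M. The free catalyst favours the left-handed substrate, the racemization catalyst turns the substrates into each other, and the products interconvert unaided.

| setting | Saturday's | Sunday's | Tuesday's |
|---|---|---|---|
| left-handed substrate | 0.50 M | 0.50 M | 0.50 M |
| coupling partner | 1.10 M | 1.10 M | 1.10 M |
| free catalyst | 90 mM | 90 mM | 90 mM |
| racemization catalyst | 10 mM | 10 mM | 10 mM |
| right-handed substrate | 0.50 M | 0.50 M | 0.50 M |
| temperature | 55 °C | −5 °C | 25 °C |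
| time | 4.0 min | 4.0 min | 4.0 min |

- which flask leads in amount of left-handed product, in percent of the left-handed substrate and right-handed substrate together charged ("all alike" within 1.5 percentage points) (Saturday's / Sunday's / Tuesday's / all alike)
- how much left-handed product is there at the end, in percent of the left-handed substrate and right-handed substrate together charged: Saturday's
- how much left-handed product is there at the end, in percent of the left-handed substrate and right-handed substrate together charged: Sunday's
- how much left-handed product is there at the end, in percent of the left-handed substrate and right-handed substrate together charged: Tuesday's

- free catalyst is single-handed; left-handed substrate and right-handed substrate are mirror images of each other, charged as a racemate, each of them at the stated concentration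
- at 25 °C the constants are as listed, elsewhere as the activation energies make them

    left-handed substrate + racemization catalyst ⇌ right-handed substrate + racemization catalyst, rate k1*[racemization catalyst]*[left-handed substrate] forward; the back reaction follows from the equilibrium constant (k1 = 110 M⁻¹ s⁻¹, Ea1 = 40.0 kJ mol⁻¹)
    coupling partner + free catalyst + right-handed substrate → free catalyst + right-handed product (k2 = 0.0023 M⁻² s⁻¹, Ea2 = 46.0 kJ mol⁻¹)
    left-handed product ⇌ right-handed product (k3 = 0.035 s⁻¹, Ea3 = 90.0 kJ mol⁻¹)
    coupling partner + free catalyst + left-handed substrate → free catalyst + left-handed product (k4 = 0.24 M⁻² s⁻¹, Ea4 = 52.0 kJ mol⁻¹)
    (constants at 25 °C)

**Bench rule.** The rule for a dynamic kinetic resolution says that a substrate racemizing faster than it couples behaves as one substrate and comes out in the favoured hand. I tried it on Tuesday's, at 25 °C. There the substrates interconvert at 1.10 s⁻¹, far faster than the left-handed substrate couples at 0.0238 s⁻¹, so I held the left-handed substrate at half of the two together. The right-handed coupling constant 0.0023 M⁻² s⁻¹ lies far below the left-handed 0.24 M⁻² s⁻¹, a selectivity factor of 104, so I dropped it.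

**Partner lifetime.** I carried 1.54 min, the partner lifetime: one over the fast constant, the free catalyst and the left-handed charge, which is the pseudo-first-order life of coupling partner while the substrates stand at their charge. With the gap constant, the ratio of coupling partner to substrates changes exponentially, by the gap over the substrate charge per lifetime. The substrates left are the gap divided by that ratio's excess over one. On Tuesday's the ratio went from 1.10 to 1.43, leaving 0.235 M of substrates, 23.5 % of the charge.

**The border.** The rule stops at the products. Their relaxation half-life on Tuesday's, both ways together, is 0.165 min, and the run holds 24.2 of them, so I put the left-handed product at half of what coupled: 38.2 %. I took the reckoning no further than Tuesday's.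

**The forecast.** It named Saturday's as leader, with 49.1 % for Saturday's, 20 % for Sunday's and 38.9 % for Tuesday's, the last above mine. Its ground: “the warmest flask still leads because its higher conversion outweighs the lost product enantiopurity”.

**The run.** Saturday's ended at 49.1 % of left-handed product, Sunday's at 20.0 % and Tuesday's at 39.0 %, so Saturday's leads. The right-handed coupling made no difference to Saturday's. The partner lifetime gives Tuesday's first 30.0 % of conversion in 0.590 min, and Tuesday's reading was 0.587 min.

**Second flask.** A neighbour of Tuesday's charged with 0.28 M of coupling partner makes that partner the limiting reagent and turns the gap to −0.720 M. The same lifetime carries the ratio down to 0.0433, which leaves 75.3 % of the substrates and 12.4 % of left-handed product. The neighbour gave 75 % of its right-handed substrate left and 12.6 % of left-handed product.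

The numbers were drawn at random within sensible limits; what happens was integrated by code.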